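**Retrosynthetic overview**

1. Target 21 ⇐ C6–prenyl bond (Stille coupling on the 6-iodide 19, C6 being the only free position of ring A) ⇐ hydrogenolysis of the 5,7-dibenzyl ether 17.
2. Ring C of 17 is closed last, by forming the C2–C3 bond: the seven-membered benzylidene acetal 14 (O1–C2–O3–C3=C4–C4a–C8a) contracts to the pyranone under chiral silylium/IDPi ion-pair catalysis; C2 is set by the catalyst, C3 (trans) by the substrate.
3. Enabling feature: C2 of ring C carries both the ring oxygen O1 and the phenyl ring B, so it can leave an acetal as a stabilised O1-aryl oxocarbenium ion; C3 is the α-carbon of the C4 aryl ketone and carries a hydroxyl oxygen (O3) that can act as a temporary tether from C3 to C2.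
4. Acetal 12 ⇐ hydroxy ketone 10 + benzaldehyde dimethyl acetal (brings C2 and ring B); 10 ⇐ 3,5-bis(benzyloxy)phenol by two MOM-directed ortho-lithiations (C8 oxygen first, then the C4–C3 unit at C4a).
5. Order of rings: rings A and B are bought; the temporary seven-membered acetal ring is made in step 6, ring C in step 8.

Key step: step 8

Remark: flavonoid numbering (O1, C2, C3, C4, C4a, C5 to C8, C8a) is used for ring positions throughout.
Assumption: compounds 1, 7, 11 and 20 are taken as commercial.
Assumption: the antipode of the IDPi catalyst leading to the (2R) series is the one used; the sense is to be fixed in a first run (circular dichroism of 17).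

**Route**

Step 1
Reactants: 1 3,5-bis(benzyloxy)phenol
Product: 2 1,3-bis(benzyloxy)-5-(methoxymethoxy)benzene
Conditions: NaH, MOMCl, DMF, 0 °C to rt
Reagents that add atoms: chloromethyl methyl ether, COCCl
Why: Williamson-type O-alkylation of the sodium phenoxide gives the methoxymethyl ether that later directs both ortho-lithiations and is the only aryl ether cleaved by dilute acid.

Step 2
Reactants: 2 1,3-bis(benzyloxy)-5-(methoxymethoxy)benzene
Product: 5 2,4-bis(benzyloxy)-6-(methoxymethoxy)phenol, via aryllithium 3 (not isolated), via dimethyl arylboronate 4 (not isolated)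
Conditions: n-BuLi, THF, −20 to 0 °C; B(OMe)3, −78 °C to rt; AcOH, 30% H2O2, 0 °C to rt
Reagents that add atoms: hydrogen peroxide, OO; n-butyllithium, [Li]CCCC (lithium of 3 only); trimethyl borate, COB(OC)OC (boron ester of 4 only)
Why: Directed ortho-metalation is steered by the chelating methoxymethoxy group to the carbon between it and a benzyloxy group, and borylation followed by oxidative C–B to C–O conversion places the future C8 oxygen next to the future O1.

Step 3
Reactants: 5 2,4-bis(benzyloxy)-6-(methoxymethoxy)phenol
Product: 6 1,5-bis(benzyloxy)-2-methoxy-3-(methoxymethoxy)benzene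
Conditions: MeI, K2CO3, acetone, reflux
Reagents that add atoms: iodomethane, CI
Why: Williamson methylation of the only free hydroxyl fixes the C8 methoxy group before the second lithiation.

Step 4
Reactants: 6 1,5-bis(benzyloxy)-2-methoxy-3-(methoxymethoxy)benzene; 7 2-[(tert-butyldimethylsilyl)oxy]-N-methoxy-N-methylacetamide
Product: 9 1-[2,4-bis(benzyloxy)-5-methoxy-6-(methoxymethoxy)phenyl]-2-[(tert-butyldimethylsilyl)oxy]ethan-1-one, via aryllithium 8 (not isolated)
Conditions: n-BuLi, THF, −20 to 0 °C; then 7, −78 to 0 °C; H2O
Reagents that add atoms: n-butyllithium, [Li]CCCC (lithium of 8 only)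
Why: A second directed ortho-metalation can only take the remaining position next to the methoxymethoxy group, and the aryllithium adds once to the Weinreb amide (stable chelated tetrahedral intermediate) to give the ketone that holds C4 and C3 with its oxygen.

Step 5
Reactants: 9 1-[2,4-bis(benzyloxy)-5-methoxy-6-(methoxymethoxy)phenyl]-2-[(tert-butyldimethylsilyl)oxy]ethan-1-one
Product: 10 1-[4,6-bis(benzyloxy)-2-hydroxy-3-methoxyphenyl]-2-hydroxyethan-1-one
Conditions: HCl (2 M), MeOH/THF, 40 °C
Reagents that add atoms: none
Why: Acid-catalysed acetal exchange removes the methoxymethyl group (assisted by the ortho carbonyl) and solvolyses the primary silyl ether, while benzyl and methyl ethers are stable.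

Step 6
Reactants: 10 1-[4,6-bis(benzyloxy)-2-hydroxy-3-methoxyphenyl]-2-hydroxyethan-1-one; 11 benzaldehyde dimethyl acetal
Product: 12 6,8-bis(benzyloxy)-9-methoxy-2-phenyl-4H-1,3-benzodioxepin-5-one (racemic)
Conditions: PPTS (cat.), toluene, 5 Å molecular sieves, 60 °C
Reagents that add atoms: none
Why: Acid-catalysed transacetalisation with removal of methanol ties the phenolic O1 and the primary hydroxyl O3 to the benzaldehyde carbon as a seven-membered cyclic acetal, the pyridinium acid being too weak to enolise the ketone and start the rearrangement.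

Step 7
Reactants: 12 6,8-bis(benzyloxy)-9-methoxy-2-phenyl-4H-1,3-benzodioxepin-5-one
Product: 14 6,8-bis(benzyloxy)-5-[(tert-butyldimethylsilyl)oxy]-9-methoxy-2-phenyl-2H-1,3-benzodioxepine (racemic), via potassium enolate 13 (not isolated)
Conditions: KN(SiMe3)2, THF, −78 °C; TBSCl, −78 to 0 °C
Reagents that add atoms: tert-butyldimethylsilyl chloride, CC(C)(C)[Si](C)(C)Cl; potassium bis(trimethylsilyl)amide, C[Si](C)(C)[N-][Si](C)(C)C.[K+] (potassium of 13 only)
Why: Kinetic deprotonation at the only enolisable position and O-silylation of the potassium enolate give the silyl enol ether under basic conditions, so that the acid-labile acetal is untouched.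

Step 8
Reactants: 14 6,8-bis(benzyloxy)-5-[(tert-butyldimethylsilyl)oxy]-9-methoxy-2-phenyl-2H-1,3-benzodioxepine
Product: 17 (2R,3R)-5,7-bis(benzyloxy)-3-hydroxy-8-methoxy-2-phenylchroman-4-one, via oxocarbenium ion 15 (not isolated), via silyl ether 16 (not isolated)
Conditions: IDPi (3 mol%, the antipode that furnishes the drawn configuration; imidodiphosphorimidate (ArO)2P(=NTf)–NH–P(=NTf)(OAr)2 built from two 3,3'-bis[3,5-bis(trifluoromethyl)phenyl]-BINOL units of the same hand), toluene, −60 °C; then HF·pyridine, THF, 0 °C
Reagents that add atoms: none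
Why: Proposed new method: the silylated IDPi (formed by protodesilylation of a trace of 14) silylates the acetal oxygen O3, the C2–O3 bond ionises to the E-configured O1-aryl oxocarbenium ion 15, which is held as a contact ion pair inside the chiral IDPi anion, and the freed 1,2-bis(silyloxy)alkene adds through C3 to C2 in an intramolecular Mukaiyama-type step, after which the C4 silyloxocarbenium passes its silyl group to the next molecule of 14, so that the seven-membered acetal contracts to the pyranone 16 with silylium as chain carrier. The closest known reaction types are the Petasis–Ferrier and anomeric oxygen-to-carbon rearrangements of enol-ether acetals, their chiral-phosphoric-acid-catalysed enantioselective form on cyclic vinyl acetals, and IDPi/silylium-catalysed additions of silyl enol ethers to oxocarbenium ions; what is new is the 1,2-shift of a benzylidene acetal carbon onto an enediol silyl ether with catalyst-controlled absolute configuration. Ring C closes in a 6-endo-trig (enol-endo) mode at the oxocarbenium carbon, whereas attack through C4 would be a 5-endo closure to a less stabilised cation. C2 is set by the catalyst, which selects the face of the oxocarbenium ion within the confined ion pair, and C3 by the substrate, because the enol geometry inherited from the seven-membered ring (O3 cis to the aryl group) and the E-oxocarbenium combine in a disrotatory-type closure that puts phenyl and silyloxy trans, the arrangement that is also the more stable diequatorial one. The step needs chemoselective ionisation, secured by 14 holding a single acetal (benzyl and methyl ethers should not ionise at −60 °C) and by the alternative C2–O1 cleavage being reversible and unproductive, and enantioface control, secured by the counter-anion. Buffered HF·pyridine then frees the C3 hydroxyl without touching C2 or C3.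

Step 9
Reactants: 17 (2R,3R)-5,7-bis(benzyloxy)-3-hydroxy-8-methoxy-2-phenylchroman-4-one
Product: 18 (2R,3R)-3,5,7-trihydroxy-8-methoxy-2-phenylchroman-4-one
Conditions: H2 (1 atm), Pd/C, EtOAc, rt
Reagents that add atoms: none
Why: Hydrogenolysis cleaves the two O-benzyl ethers under neutral conditions that leave the aryl ketone and both stereocenters unchanged, the ring C–O1 bond at C2 being far slower to cleave than benzyl aryl ethers.

Step 10
Reactants: 18 (2R,3R)-3,5,7-trihydroxy-8-methoxy-2-phenylchroman-4-one
Product: 19 (2R,3R)-3,5,7-trihydroxy-6-iodo-8-methoxy-2-phenylchroman-4-one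
Conditions: NIS, DMF, 0 °C, dark
Reagents that add atoms: N-iodosuccinimide, O=C1CCC(=O)N1I
Why: Electrophilic aromatic iodination can only occur at C6, the single free position of the phloroglucinol-type ring A, which is activated by both flanking hydroxyl groups.

Step 11
Reactants: 19 (2R,3R)-3,5,7-trihydroxy-6-iodo-8-methoxy-2-phenylchroman-4-one; 20 tributyl(3-methylbut-2-en-1-yl)stannane
Product: 21 (2R,3R)-3,5,7-trihydroxy-8-methoxy-6-(3-methylbut-2-en-1-yl)-2-phenylchroman-4-one
Conditions: Pd(PPh3)4 (zerovalent palladium, 10 mol%), DMF, 80 °C, degassed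
Reagents that add atoms: none
Why: Stille coupling, in which the prenylpalladium intermediate reductively eliminates at its unsubstituted terminus to give the linear 3-methylbut-2-enyl group, runs without base so that the base-sensitive C2 and C3 stereocenters of the dihydroflavonol are not epimerised.

**Compound list**

1 | 3,5-bis(benzyloxy)phenol | Oc1cc(OCc2ccccc2)cc(OCc2ccccc2)c1 | starting material
2 | 1,3-bis(benzyloxy)-5-(methoxymethoxy)benzene | COCOc1cc(OCc2ccccc2)cc(OCc2ccccc2)c1 | intermediate
3 | [2,4-bis(benzyloxy)-6-(methoxymethoxy)phenyl]lithium | COCOc1cc(OCc2ccccc2)cc(OCc2ccccc2)c1[Li] | intermediate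
4 | dimethyl [2,4-bis(benzyloxy)-6-(methoxymethoxy)phenyl]boronate | COCOc1cc(OCc2ccccc2)cc(OCc2ccccc2)c1B(OC)OC | intermediate
5 | 2,4-bis(benzyloxy)-6-(methoxymethoxy)phenol | COCOc1cc(OCc2ccccc2)cc(OCc2ccccc2)c1O | intermediate
6 | 1,5-bis(benzyloxy)-2-methoxy-3-(methoxymethoxy)benzene | COCOc1cc(OCc2ccccc2)cc(OCc2ccccc2)c1OC | intermediate
7 | 2-[(tert-butyldimethylsilyl)oxy]-N-methoxy-N-methylacetamide | CON(C)C(=O)CO[Si](C)(C)C(C)(C)C | starting material
8 | [2,4-bis(benzyloxy)-5-methoxy-6-(methoxymethoxy)phenyl]lithium | COCOc1c([Li])c(OCc2ccccc2)cc(OCc2ccccc2)c1OC | intermediate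
9 | 1-[2,4-bis(benzyloxy)-5-methoxy-6-(methoxymethoxy)phenyl]-2-[(tert-butyldimethylsilyl)oxy]ethan-1-one | COCOc1c(C(=O)CO[Si](C)(C)C(C)(C)C)c(OCc2ccccc2)cc(OCc2ccccc2)c1OC | intermediate
10 | 1-[4,6-bis(benzyloxy)-2-hydroxy-3-methoxyphenyl]-2-hydroxyethan-1-one | COc1c(O)c(C(=O)CO)c(OCc2ccccc2)cc1OCc1ccccc1 | intermediate
11 | benzaldehyde dimethyl acetal | COC(OC)c1ccccc1 | starting material
12 | 6,8-bis(benzyloxy)-9-methoxy-2-phenyl-4H-1,3-benzodioxepin-5-one (racemic) | COc1c2OC(c3ccccc3)OCC(=O)c2c(OCc2ccccc2)cc1OCc1ccccc1 | intermediate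
13 | potassium 6,8-bis(benzyloxy)-9-methoxy-2-phenyl-2H-1,3-benzodioxepin-5-olate (racemic) | COc1c2OC(c3ccccc3)OC=C([O-])c2c(OCc2ccccc2)cc1OCc1ccccc1.[K+] | intermediate
14 | 6,8-bis(benzyloxy)-5-[(tert-butyldimethylsilyl)oxy]-9-methoxy-2-phenyl-2H-1,3-benzodioxepine (racemic) | COc1c2OC(c3ccccc3)OC=C(O[Si](C)(C)C(C)(C)C)c2c(OCc2ccccc2)cc1OCc1ccccc1 | intermediate
15 | (E)-benzylidene{3,5-bis(benzyloxy)-2-[(E)-1,2-bis(tert-butyldimethylsilyloxy)vinyl]-6-methoxyphenyl}oxonium (cation of the ion pair with the IDPi anion) | COc1c(/[O+]=C/c2ccccc2)c(/C(O[Si](C)(C)C(C)(C)C)=C\O[Si](C)(C)C(C)(C)C)c(OCc2ccccc2)cc1OCc1ccccc1 | intermediate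
16 | (2R,3R)-5,7-bis(benzyloxy)-3-[(tert-butyldimethylsilyl)oxy]-8-methoxy-2-phenylchroman-4-one | COc1c(OCc3ccccc3)cc(OCc3ccccc3)c2c1O[C@H](c1ccccc1)[C@@H](O[Si](C)(C)C(C)(C)C)C2=O | intermediate
17 | (2R,3R)-5,7-bis(benzyloxy)-3-hydroxy-8-methoxy-2-phenylchroman-4-one | COc1c(OCc3ccccc3)cc(OCc3ccccc3)c2c1O[C@H](c1ccccc1)[C@@H](O)C2=O | intermediate
18 | (2R,3R)-3,5,7-trihydroxy-8-methoxy-2-phenylchroman-4-one | COc1c(O)cc(O)c2c1O[C@H](c1ccccc1)[C@@H](O)C2=O | intermediate
19 | (2R,3R)-3,5,7-trihydroxy-6-iodo-8-methoxy-2-phenylchroman-4-one | COc1c(O)c(I)c(O)c2c1O[C@H](c1ccccc1)[C@@H](O)C2=O | intermediate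
20 | tributyl(3-methylbut-2-en-1-yl)stannane | CCCC[Sn](CCCC)(CCCC)CC=C(C)C | starting material
21 | (2R,3R)-3,5,7-trihydroxy-8-methoxy-6-(3-methylbut-2-en-1-yl)-2-phenylchroman-4-one | COc1c(O)c(CC=C(C)C)c(O)c2c1O[C@H](c1ccccc1)[C@@H](O)C2=O | target

**Summary**

Total step count: 11. Longest linear sequence: 11 steps (from 1).

Steps most likely to fail:

1. Step 8 (Proposed new method). What may go wrong: ionisation of the acetal without ring closure (silyl transfer and loss of the benzylidene unit), or weak face discrimination in the ion pair, so that 17 would form with low enantiomeric purity. Fallback (known chemistry): it sets out from 6. Ortho-lithiation as in step 4 and acylation with N-methoxy-N-methylacetamide should give 1-[2,4-bis(benzyloxy)-5-methoxy-6-(methoxymethoxy)phenyl]ethan-1-one F1. Claisen–Schmidt condensation with benzaldehyde (KOH, EtOH) should give the chalcone (E)-1-[2,4-bis(benzyloxy)-5-methoxy-6-(methoxymethoxy)phenyl]-3-phenylprop-2-en-1-one F2. Juliá–Colonna epoxidation (poly-L-leucine, urea–H2O2, DBU, THF) should give [2,4-bis(benzyloxy)-5-methoxy-6-(methoxymethoxy)phenyl][(2R,3S)-3-phenyloxiran-2-yl]methanone F3. HCl in MeOH/THF at 50 °C then removes the methoxymethyl group, and the freed phenol opens the epoxide at the benzylic carbon with inversion (6-endo) to give the trans-dihydroflavonol; the route is rejoined at 17.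

2. Step 6. What may go wrong: the ring–chain equilibrium may not favour the seven-membered mixed aryl/alkyl acetal, or the acid may start acetal exchange to oligomers and a racemic rearrangement before 12 is isolated. Fallback: it sets out from 10. Silylation of both hydroxyl groups (Me3SiCl, Et3N, CH2Cl2) should give 1-[4,6-bis(benzyloxy)-3-methoxy-2-(trimethylsilyloxy)phenyl]-2-(trimethylsilyloxy)ethan-1-one F4, which is condensed with benzaldehyde by kinetic silyl-transfer acetalisation (cat. Me3SiOTf, CH2Cl2, −78 °C) instead of thermodynamic transacetalisation; the route is rejoined at 12.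

3. Step 11. What may go wrong: protodeiodination of the hindered, electron-rich aryl iodide, or allyl transposition during transmetalation leading to the 1,1-dimethylallyl isomer. Fallback: it sets out from 18 and leaves out 19. Direct Friedel–Crafts prenylation with 2-methylbut-3-en-2-ol and BF3·OEt2 in dioxane at rt is used; C6 is the only free nucleophilic carbon of ring A, so C-alkylation can only lead to 21, where the route is rejoined; no new compound arises (F0).

**Further compounds**

F1 | step 8 | 1-[2,4-bis(benzyloxy)-5-methoxy-6-(methoxymethoxy)phenyl]ethan-1-one | COCOc1c(C(C)=O)c(OCc2ccccc2)cc(OCc2ccccc2)c1OC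
F2 | step 8 | (E)-1-[2,4-bis(benzyloxy)-5-methoxy-6-(methoxymethoxy)phenyl]-3-phenylprop-2-en-1-one | COCOc1c(C(=O)/C=C/c2ccccc2)c(OCc2ccccc2)cc(OCc2ccccc2)c1OC
F3 | step 8 | [2,4-bis(benzyloxy)-5-methoxy-6-(methoxymethoxy)phenyl][(2R,3S)-3-phenyloxiran-2-yl]methanone | COCOc1c(C(=O)[C@@H]2O[C@H]2c2ccccc2)c(OCc2ccccc2)cc(OCc2ccccc2)c1OC
F4 | step 6 | 1-[4,6-bis(benzyloxy)-3-methoxy-2-(trimethylsilyloxy)phenyl]-2-(trimethylsilyloxy)ethan-1-one | COc1c(O[Si](C)(C)C)c(C(=O)CO[Si](C)(C)C)c(OCc2ccccc2)cc1OCc1ccccc1
F0 | step 11 | none | none
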